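**One molecule.** Follow a molecule of Q through epsilon and zeta. It meets two forks: either it has reacted by the end or it has not, and if it has reacted, it stands, J aside, as L or as G. G appears after L in both earlier runs.

| setting | south-east | north-west | epsilon | zeta |
|---|---|---|---|---|
| Q | 2 M | 2 M | 2.0 M | 2.0 M |
| Z | 2 M | 2 M | 2.00 M | 2.00 M |
| X | 50 mM (in portions, 3) | 200 mM (in portions, 3) | 100 mM (in portions, 3) | 100 mM (in portions, 3) |
| remark | run made earlier; portions every 1.0 min | run made earlier; portions every 1.0 min | the portions of X follow each other after 1.0 min, the first at the start | the portions of X follow each other after 1.0 min, the first at the start |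
| time |  |  | 40 min | 80 min |

| run | time / min | G / % | Q / % | J / % | L / % |
|---|---|---|---|---|---|
| south-east | 4.00 | 0 | 92 | 2 | 6 |
| south-east | 12.0 | 8 | 73 | 2 | 19 |
| south-east | 20.0 | 13 | 61 | 1 | 26 |
| south-east | 30.0 | 19 | 48 | 0 | 35 |
| north-west | 2.50 | 0 | 84 | 5 | 12 |
| north-west | 6.00 | 3 | 60 | 5 | 35 |
| north-west | 15.0 | 22 | 21 | 7 | 53 |
| north-west | 30.0 | 38 | 4 | 5 | 53 |

(standard deviation of a reading: 1.5 percentage points)

- which of these there is most of at the end, counted by the Q in it, epsilon (L / Q / J / G)
- which of these there is most of at the end, counted by the Q in it, zeta (L / Q / J / G)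
- how much there is at the end of the one of these that leads, in percent of the Q charged: epsilon
- how much there is at the end of the one of these that leads, in percent of the Q charged: zeta

- the analysis behind the earlier runs scatters by 1.5 percentage points, standard deviation

**Second fork.** The last north-west reading gives 0.582 for the L share, the fraction of L + G standing as L. G can lead only if this share falls below 0.5, and the reading stands higher. But the north-west share was 0.707 at 15.0 min, so it fell between those two readings, and the margin in zeta, the longer flask, should be thinner.

**First fork.** With J neglected, Q can lead only if the fraction left exceeds the L share times the fraction reacted, which puts the fraction left above 36.8%. The pseudo-first-order constant of Q reads 0.0245 min⁻¹ at 50 mM of X and 0.104 min⁻¹ at 200 mM. [X] of 100 mM lies midway on a logarithmic scale, so the geometric mean, 0.0505 min⁻¹, is taken for it. With that constant epsilon is reckoned to keep 13.3% of its Q, less than the critical fraction, and zeta 1.77%.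

**Own reckoning.** L should lead in both flasks. Taking the north-west share over and neglecting J, which reads 7% or less in the earlier runs, epsilon is reckoned near 50.5%. For zeta the same share gives 57.2%, which overstates L if the share goes on falling after that last reading.

**The forecast.** It gives L at 50% for epsilon and L at 52% for zeta, on these grounds: "This suggests a reversible L⇌G step". Its figure for zeta stands below the 57.2% reckoned here.

**The result.**

    Q + X → J (k = 0.0210 M⁻¹ s⁻¹)
    Z + J ⇌ E (K = 0.160 M⁻¹, k = 0.0170 M⁻¹ s⁻¹)
    E → X + L (k = 0.610 s⁻¹)
    L ⇌ G (K = 0.920, k = 9.70 × 10⁻⁴ s⁻¹)
    L → D (k = 8.70 × 10⁻⁷ s⁻¹)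

L leads, at 48.7% in epsilon and 51.1% in zeta. With the undoing of G into L struck out, L in epsilon ends at 23.7%. The L share of 0.582, applied to what epsilon holds outside Q and J, gives 49.5%. The neighbour like epsilon but with 1.2 M of Z keeps Q at 39.3%, above the critical 36.8%, and Q leads there. The same share gives 32.6% for that neighbour, whose L stands at 31.7%.

(The earlier runs and the new flask were computed for substances that don't exist; scatter was added.)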